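**Plan**

1. Retrosynthesis: the 4'-O–Si bond is cut last. Ring A is then cut at C4a–C5 and C8–C8a, which gives a C4a-sulfinylated (S)-2-aryl-2,3-dihydropyran-4-one and a geranyl-bearing 1-methoxy-3-silyloxydiene. The pyranone is cut at O1–C2 and C2–C3 (aryl aldehyde plus silyloxydiene), and the diene at the bond between the future C8 and geranyl C1'.
2. Enabling feature: without ring A, ring C is a 2-aryl-2,3-dihydropyran-4-one. Its C4a=C8a alkene (C4a α to the C4 carbonyl, C8a bound to O1) becomes a dienophile once C4a carries a sulfinyl group, and C2 is an aldehyde-derived carbon open to a catalytic asymmetric hetero-Diels–Alder reaction.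
3. Forward order: ring C (step 2), sulfinyl activation of C4a (steps 3–4), diene (steps 5–6), ring A by Diels–Alder addition and aromatization (step 7), desilylation (step 8).
4. Stereochemistry: the only stereocentre, C2 (S), is set in step 2 by the (S)-BINOL/Ti(OiPr)4 catalyst and no later step breaks a bond to it. The geranyl E-alkene comes with geranyl bromide.
5. A sulfinyl group is preferred to a halogen at C4a because H8a is not acidic and lies cis to the C4a substituent in the adduct. That geometry suits a thermal syn-elimination (Ei) but not an anti E2 loss of HX.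

Key step: step 7

Assumption 1: (S)-BINOL/Ti(OiPr)4 is taken to give the 2S dihydropyranone, by analogy with the sense of the BINOL/Ti(OiPr)4 carbonyl allylation. The configuration of 5 is to be confirmed, and (R)-BINOL is used if the sense proves opposite.

Assumption 2: sulfoxides 7, 13 and 14 are mixtures at sulfur, and 13 and 14 also at the transient ring A centres. These centres are left undefined in the SMILES because step 7 destroys all of them.

**Route**

Step 1
Reactants: 1 4-hydroxybenzaldehyde
Product: 2 4-(tert-butyldimethylsilyloxy)benzaldehyde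
Conditions: TBSCl, imidazole, DMF, rt
Reagents that add atoms: tert-butyldimethylsilyl chloride, CC(C)(C)[Si](C)(C)Cl
Why: Standard imidazole-mediated O-silylation of a phenol; the silyl ether is chosen because it can later be removed with bifluoride without acid (geranyl phenol) or base (flavanone C2).

Step 2
Reactants: 2 4-(tert-butyldimethylsilyloxy)benzaldehyde; 3 (E)-1-methoxy-3-(trimethylsilyloxy)buta-1,3-diene
Product: 5 (2S)-2-[4-(tert-butyldimethylsilyloxy)phenyl]-2,3-dihydro-4H-pyran-4-one, via silylated aldol adduct 4 (not isolated)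
Conditions: (S)-BINOL (20 mol%), Ti(OiPr)4 (10 mol%), 4 Å MS, Et2O, −20 °C; then TFA, CH2Cl2, 0 °C
Reagents that add atoms: none
Why: Catalytic asymmetric formal hetero-Diels–Alder reaction (enantioselective Mukaiyama aldol addition, then acid-induced cyclization with loss of methanol), in which the chiral BINOL–titanium complex shields one face of the aldehyde and so sets C2 as S.

Step 3
Reactants: 5 (2S)-2-[4-(tert-butyldimethylsilyloxy)phenyl]-2,3-dihydro-4H-pyran-4-one
Product: 6 (2S)-2-[4-(tert-butyldimethylsilyloxy)phenyl]-5-(phenylthio)-2,3-dihydro-4H-pyran-4-one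
Conditions: PhSCl, pyridine, CH2Cl2, −78 °C→0 °C
Reagents that add atoms: benzenesulfenyl chloride, ClSc1ccccc1
Why: Electrophilic α-sulfenylation of a vinylogous ester: the enol-ether carbon C5 attacks sulfur and pyridine removes HCl, the same addition–elimination reactivity as α-halogenation of dihydropyranones.

Step 4
Reactants: 6 (2S)-2-[4-(tert-butyldimethylsilyloxy)phenyl]-5-(phenylthio)-2,3-dihydro-4H-pyran-4-one
Product: 7 (2S)-2-[4-(tert-butyldimethylsilyloxy)phenyl]-5-(phenylsulfinyl)-2,3-dihydro-4H-pyran-4-one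
Conditions: mCPBA (1.0 equiv), CH2Cl2, −78 °C→−30 °C
Reagents that add atoms: 3-chloroperoxybenzoic acid, OOC(=O)c1cccc(Cl)c1
Why: Chemoselective sulfide-to-sulfoxide oxidation with one equivalent of peracid at low temperature; the push–pull alkene is a poor epoxidation substrate, and the unselectively formed sulfur centre does not matter because sulfur is expelled in step 7.

Step 5
Reactants: 8 (E)-4-methoxybut-3-en-2-one; 9 geranyl bromide
Product: 11 (1E,6E)-1-methoxy-7,11-dimethyldodeca-1,6,10-trien-3-one, via lithium dienolate 10 (not isolated)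
Conditions: LiN(SiMe3)2, THF, −78 °C (8 in excess); then 9, DMPU, −78 °C→−20 °C
Reagents that add atoms: none
Why: Kinetic α′-deprotonation of a vinylogous ester and C-alkylation with a reactive allylic bromide (Stork–Danheiser-type alkylation); the methyl group is the only enolizable position and SN2 attack keeps the geranyl E-alkene.

Step 6
Reactants: 11 (1E,6E)-1-methoxy-7,11-dimethyldodeca-1,6,10-trien-3-one
Product: 12 (1E,3Z,6E)-1-methoxy-7,11-dimethyl-3-(trimethylsilyloxy)dodeca-1,3,6,10-tetraene
Conditions: TMSOTf, Et3N, Et2O, 0 °C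
Reagents that add atoms: trimethylsilyl trifluoromethanesulfonate, C[Si](C)(C)OS(=O)(=O)C(F)(F)F
Why: Soft enolization and O-silylation of the only enolizable α-CH2; the Z enol ether is expected to predominate, which places the geranyl chain on the outside of the s-cis diene.

Step 7
Reactants: 7 (2S)-2-[4-(tert-butyldimethylsilyloxy)phenyl]-5-(phenylsulfinyl)-2,3-dihydro-4H-pyran-4-one; 12 (1E,3Z,6E)-1-methoxy-7,11-dimethyl-3-(trimethylsilyloxy)dodeca-1,3,6,10-tetraene
Product: 15 (2S)-2-[4-(tert-butyldimethylsilyloxy)phenyl]-8-[(2E)-3,7-dimethylocta-2,6-dien-1-yl]-7-hydroxychroman-4-one, via cis-fused sulfinyl cycloadduct 13 (not isolated), via sulfinyl enedione 14 (not isolated)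
Conditions: ZnCl2 (0.5 equiv), THF–PhMe, −20 °C→rt; then TFA (cat.), 0 °C; aq. NaHCO3 wash; then PhMe, 80 °C
Reagents that add atoms: none
Why: Proposed new method: diene 12 should add in a normal-demand, zinc-chelate-assisted [4+2] fashion (or by Mukaiyama–Michael addition and ring closure) across C4a=C8a of the β-keto vinyl sulfoxide 7, its silyl-enol-ether terminus (future C8) bonding to the oxygen-bearing β-carbon C8a and its methoxy terminus (future C5) to the sulfinyl-bearing C4a, so that ring A closes as a six-membered carbocycle by cycloaddition with a cis ring fusion. The closest known chemistry is the Diels–Alder addition and aromatization of 1-methoxy-3-silyloxydienes with sulfinyl-activated enones and quinones and with 3-acceptor-substituted chromones. Catalytic acid then converts the β-methoxy silyl enol ether of 13 into the C5=C6 enone of 14, which leaves H8a as the only β-hydrogen available to the sulfoxide. Warming should trigger the thermal syn-elimination (Ei) of benzenesulfenic acid across C4a–C8a, possible because suprafacial addition places sulfur and H8a cis, and ring A then aromatizes to the C7 phenol by keto–enol tautomerism. The regiochemistry needed (geranyl at C8, oxygen at C7) rests on matched polarization, with both acceptors on C4a making C8a the electrophilic carbon and the silyloxy group making the geranyl-bearing diene terminus the nucleophilic one, and on the Z enol-ether geometry that keeps the chain outside the s-cis diene. No new stereocentre survives (C4a, C5, C8, C8a and sulfur are all flattened or lost), and C2 is remote from every reacting atom and sees neither strong base nor strong acid.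

Step 8
Reactants: 15 (2S)-2-[4-(tert-butyldimethylsilyloxy)phenyl]-8-[(2E)-3,7-dimethylocta-2,6-dien-1-yl]-7-hydroxychroman-4-one
Product: 16 (2S)-7,4'-dihydroxy-8-geranylflavanone
Conditions: KHF2, MeOH, rt
Reagents that add atoms: none
Why: Bifluoride cleavage of a phenolic silyl ether under near-neutral conditions, which should spare the acid-sensitive ortho-geranyl phenol and the base-sensitive C2 centre.

**Compound list**

1 | 4-hydroxybenzaldehyde | O=Cc1ccc(O)cc1 | starting material
2 | 4-(tert-butyldimethylsilyloxy)benzaldehyde | O=Cc1ccc(O[Si](C)(C)C(C)(C)C)cc1 | intermediate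
3 | (E)-1-methoxy-3-(trimethylsilyloxy)buta-1,3-diene | CO/C=C/C(=C)O[Si](C)(C)C | starting material
4 | (1E,5S)-5-[4-(tert-butyldimethylsilyloxy)phenyl]-1-methoxy-5-(trimethylsilyloxy)pent-1-en-3-one (not isolated) | CO/C=C/C(=O)C[C@H](O[Si](C)(C)C)c1ccc(O[Si](C)(C)C(C)(C)C)cc1 | intermediate
5 | (2S)-2-[4-(tert-butyldimethylsilyloxy)phenyl]-2,3-dihydro-4H-pyran-4-one | C1=CO[C@H](c2ccc(O[Si](C)(C)C(C)(C)C)cc2)CC1=O | intermediate
6 | (2S)-2-[4-(tert-butyldimethylsilyloxy)phenyl]-5-(phenylthio)-2,3-dihydro-4H-pyran-4-one | c1ccccc1SC1=CO[C@H](c2ccc(O[Si](C)(C)C(C)(C)C)cc2)CC1=O | intermediate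
7 | (2S)-2-[4-(tert-butyldimethylsilyloxy)phenyl]-5-(phenylsulfinyl)-2,3-dihydro-4H-pyran-4-one (both sulfur epimers) | O=S(c1ccccc1)C1=CO[C@H](c2ccc(O[Si](C)(C)C(C)(C)C)cc2)CC1=O | intermediate
8 | (E)-4-methoxybut-3-en-2-one | CO/C=C/C(C)=O | starting material
9 | geranyl bromide, (2E)-1-bromo-3,7-dimethylocta-2,6-diene | CC(C)=CCC/C(C)=C/CBr | starting material
10 | lithium (E)-4-methoxybuta-1,3-dien-2-olate (not isolated) | [Li+].[O-]C(=C)/C=C/OC | intermediate
11 | (1E,6E)-1-methoxy-7,11-dimethyldodeca-1,6,10-trien-3-one | CO/C=C/C(=O)CC/C=C(\C)CCC=C(C)C | intermediate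
12 | (1E,3Z,6E)-1-methoxy-7,11-dimethyl-3-(trimethylsilyloxy)dodeca-1,3,6,10-tetraene | CO/C=C/C(O[Si](C)(C)C)=C/C/C=C(\C)CCC=C(C)C | intermediate
13 | (2S)-2-[4-(tert-butyldimethylsilyloxy)phenyl]-8-[(2E)-3,7-dimethylocta-2,6-dien-1-yl]-5-methoxy-4a-(phenylsulfinyl)-7-(trimethylsilyloxy)-2,3,4a,5,8,8a-hexahydro-4H-chromen-4-one (cis-fused, not isolated) | COC1C=C(O[Si](C)(C)C)C(C/C=C(\C)CCC=C(C)C)C2O[C@H](c3ccc(O[Si](C)(C)C(C)(C)C)cc3)CC(=O)C12S(=O)c1ccccc1 | intermediate
14 | (2S)-2-[4-(tert-butyldimethylsilyloxy)phenyl]-8-[(2E)-3,7-dimethylocta-2,6-dien-1-yl]-4a-(phenylsulfinyl)-2,3,8,8a-tetrahydro-4H-chromene-4,7(4aH)-dione (not isolated) | O=C1C=CC2(S(=O)c3ccccc3)C(=O)C[C@@H](c3ccc(O[Si](C)(C)C(C)(C)C)cc3)OC2C1C/C=C(\C)CCC=C(C)C | intermediate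
15 | (2S)-2-[4-(tert-butyldimethylsilyloxy)phenyl]-8-[(2E)-3,7-dimethylocta-2,6-dien-1-yl]-7-hydroxychroman-4-one | CC(C)=CCC/C(C)=C/Cc1c(O)ccc2c1O[C@H](c1ccc(O[Si](C)(C)C(C)(C)C)cc1)CC2=O | intermediate
16 | (2S)-7,4'-dihydroxy-8-geranylflavanone | CC(C)=CCC/C(C)=C/Cc1c(O)ccc2c1O[C@H](c1ccc(O)cc1)CC2=O | target

**Step count and risks**

Total: 8 steps. Longest linear sequence: 6 steps (1, 2, 3, 4, 7, 8). The diene branch (steps 5 and 6) joins at step 7.

Steps most likely to fail:

1. Step 7. The cycloaddition may be sluggish, because O1 donates into the dienophile and the diene terminus is substituted. ZnCl2 may ionize the benzylic C2–O1 bond and erode the enantiomeric purity. The sulfoxide may eliminate toward C5 before methanol is lost, or undergo a [2,3]-shift as an allylic sulfoxide, either of which diverts material from aromatization. The fallback uses known chemistry; it sets out from geranyl bromide 9 and returns to the route at target 16.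
   - C-Geranylation of 2,4-dihydroxyacetophenone with 9 in aqueous KOH should give 1-[3-geranyl-2,4-dihydroxyphenyl]ethanone F1 (a known but modestly selective alkylation).
   - Selective silylation of the non-chelated 4-hydroxyl (TBSCl, imidazole) should give 1-[4-(tert-butyldimethylsilyloxy)-3-geranyl-2-hydroxyphenyl]ethanone F2.
   - Condensation with N,N-dimethylformamide dimethyl acetal should give the enaminone (E)-1-[4-(tert-butyldimethylsilyloxy)-3-geranyl-2-hydroxyphenyl]-3-(dimethylamino)prop-2-en-1-one F3.
   - Mild acid (Amberlyst-15, CH2Cl2) should close it to 7-(tert-butyldimethylsilyloxy)-8-geranyl-4H-chromen-4-one F4.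
   - Asymmetric conjugate addition of 4-(tert-butyldimethylsilyloxy)phenylboronic acid (Pd(OCOCF3)2, the t-BuPyOx enantiomer that delivers 2S, NH4PF6, water, 1,2-dichloroethane, 60 °C) should give (2S)-7-(tert-butyldimethylsilyloxy)-2-[4-(tert-butyldimethylsilyloxy)phenyl]-8-geranylchroman-4-one F5.
   - KHF2 in methanol should then remove both silyl groups to give 16.

2. Step 5. Proton exchange between the product ketone and the unreacted dienolate may lead to dialkylation and self-condensation, so that little monoalkylated ketone is obtained. The fallback sets out from geranyl bromide 9 and returns at ketone 11.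
   - The lithium enolate of N-methoxy-N-methylacetamide (LiN(iPr)2, THF, −78 °C) is alkylated with 9 to give (4E)-N-methoxy-N,5,9-trimethyldeca-4,8-dienamide F6.
   - Addition of HC≡CMgBr (THF, 0 °C) should give (6E)-7,11-dimethyldodeca-6,10-dien-1-yn-3-one F7.
   - DABCO-catalysed conjugate addition of methanol at rt should then give the (E)-β-methoxy enone 11.

3. Step 3. Chlorosulfenylation across the enol ether may be followed by capture of the oxocarbenium ion and ring cleavage, or by a second sulfenylation, instead of clean loss of HCl. The fallback sets out from dihydropyranone 5 and returns at sulfide 6.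
   - α-Iodination with I2 and pyridine in CH2Cl2 should give (2S)-2-[4-(tert-butyldimethylsilyloxy)phenyl]-5-iodo-2,3-dihydro-4H-pyran-4-one F8.
   - C–S cross-coupling with thiophenol (Pd2(dba)3, Xantphos, iPr2NEt, dioxane, 80 °C) should then give 6.

**Further compounds**

F1 | step 7 | 1-[3-[(2E)-3,7-dimethylocta-2,6-dien-1-yl]-2,4-dihydroxyphenyl]ethanone | CC(=O)c1ccc(O)c(C/C=C(\C)CCC=C(C)C)c1O
F2 | step 7 | 1-[4-(tert-butyldimethylsilyloxy)-3-[(2E)-3,7-dimethylocta-2,6-dien-1-yl]-2-hydroxyphenyl]ethanone | CC(=O)c1ccc(O[Si](C)(C)C(C)(C)C)c(C/C=C(\C)CCC=C(C)C)c1O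
F3 | step 7 | (E)-1-[4-(tert-butyldimethylsilyloxy)-3-[(2E)-3,7-dimethylocta-2,6-dien-1-yl]-2-hydroxyphenyl]-3-(dimethylamino)prop-2-en-1-one | CN(C)/C=C/C(=O)c1ccc(O[Si](C)(C)C(C)(C)C)c(C/C=C(\C)CCC=C(C)C)c1O
F4 | step 7 | 7-(tert-butyldimethylsilyloxy)-8-[(2E)-3,7-dimethylocta-2,6-dien-1-yl]-4H-chromen-4-one | O=c1ccoc2c(C/C=C(\C)CCC=C(C)C)c(O[Si](C)(C)C(C)(C)C)ccc12
F5 | step 7 | (2S)-7-(tert-butyldimethylsilyloxy)-2-[4-(tert-butyldimethylsilyloxy)phenyl]-8-[(2E)-3,7-dimethylocta-2,6-dien-1-yl]chroman-4-one | CC(C)=CCC/C(C)=C/Cc1c(O[Si](C)(C)C(C)(C)C)ccc2c1O[C@H](c1ccc(O[Si](C)(C)C(C)(C)C)cc1)CC2=O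
F6 | step 5 | (4E)-N-methoxy-N,5,9-trimethyldeca-4,8-dienamide | CON(C)C(=O)CC/C=C(\C)CCC=C(C)C
F7 | step 5 | (6E)-7,11-dimethyldodeca-6,10-dien-1-yn-3-one | C#CC(=O)CC/C=C(\C)CCC=C(C)C
F8 | step 3 | (2S)-2-[4-(tert-butyldimethylsilyloxy)phenyl]-5-iodo-2,3-dihydro-4H-pyran-4-one | IC1=CO[C@H](c2ccc(O[Si](C)(C)C(C)(C)C)cc2)CC1=O
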